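**Strategy**

The hemiketal is first opened, on paper, to the 1,3-diketone; the C1''–C1' bond and an O–C2 enol-lactone bond are then cut. Everything rests on ring B: its carboxyl group on C2'' has a single free ortho carbon, C1'', and the C2 carbonyl lies two bonds beyond it. A carboxylate-directed rhodium C–H annulation of 2,4-bis(benzyloxy)benzoic acid with a keto sulfoxonium ylide therefore joins C1'' to C1' and ties C2 into an isocoumarin in one operation. The ylide holds ring A with its heptyl chain, C4 masked as a methyl enol ether, C3, C2 and the ylide carbon C1'. Unmasking, lactone opening and hydrogenolysis then let the ring A phenol close the hemiketal.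

Key step: step 8

Numbering: chromanone O1, C2, C3, C4, C4a–C8a (ring A); C1' is the exocyclic methylene; ring B is C1''–C6'', with C1'' on C1' and the carboxyl group on C2''. The target is the (2R) hemiketal.

Assumption 1: the C2 hemiketal is taken to be configurationally stable in neutral or weakly acidic, non-nucleophilic media at or below room temperature, ring–chain tautomerism through the open 1,3-diketone being its only racemisation path.

Assumption 2: the enol ether is drawn as the (E) isomer expected under equilibrating conditions; the (Z) isomer would follow the same steps, and both converge in step 9.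

**Route**

Step 1
Reactants: 1 2,4-dihydroxybenzoic acid
Product: 3 2,4-bis(benzyloxy)benzoic acid, via tribenzyl ester 2 (not isolated)
Conditions: BnBr (3.3 equiv), K2CO3, DMF, 60 °C; then NaOH, MeOH/H2O, 70 °C; then dilute aq. HCl, 0 °C
Reagents that add atoms: benzyl bromide, BrCc1ccccc1; sodium hydroxide, [Na+].[OH-]
Why: Williamson O-alkylation of both phenols and the carboxylate, followed by saponification of the benzyl ester, which leaves the aryl benzyl ethers untouched.

Step 2
Reactants: 4 3,5-bis(benzyloxy)benzyl bromide; 5 hexylmagnesium bromide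
Product: 6 1,3-bis(benzyloxy)-5-heptylbenzene
Conditions: Li2CuCl4 (3 mol %), THF, −78 → 0 °C
Reagents that add atoms: none
Why: Copper-catalysed alkylation of a benzylic bromide by a Grignard reagent (Kochi coupling) should join the benzylic carbon to the hexyl chain, and aryl benzyl ethers are inert to the Grignard reagent at this temperature.

Step 3
Reactants: 6 1,3-bis(benzyloxy)-5-heptylbenzene
Product: 7 2,4-bis(benzyloxy)-6-heptylbenzaldehyde
Conditions: POCl3, DMF, 0 → 60 °C; then H2O, 50 °C
Reagents that add atoms: N,N-dimethylformamide, CN(C)C=O; water, O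
Why: Vilsmeier–Haack formylation, in which the chloroiminium ion should attack the carbon ortho to one benzyloxy group and para to the other (next to the heptyl chain) rather than the more crowded carbon between the two ethers, as is usual for 5-alkylresorcinol diethers.

Step 4
Reactants: 7 2,4-bis(benzyloxy)-6-heptylbenzaldehyde
Product: 8 1,5-bis(benzyloxy)-2-(2,2-dibromoethenyl)-3-heptylbenzene
Conditions: CBr4, PPh3, CH2Cl2, 0 °C
Reagents that add atoms: carbon tetrabromide, BrC(Br)(Br)Br
Why: Corey–Fuchs dibromo-olefination, a Wittig reaction of the dibromomethylene ylide made in the flask, which tolerates hindered electron-rich benzaldehydes and benzyl ethers.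

Step 5
Reactants: 8 1,5-bis(benzyloxy)-2-(2,2-dibromoethenyl)-3-heptylbenzene
Product: 10 methyl 3-[2,4-bis(benzyloxy)-6-heptylphenyl]prop-2-ynoate, via lithium acetylide 9 (not isolated)
Conditions: n-BuLi (2.1 equiv), THF, −78 °C; then ClCO2Me, −78 → 0 °C
Reagents that add atoms: methyl chloroformate, COC(=O)Cl
Why: Second stage of the Corey–Fuchs sequence (bromine–lithium exchange, Fritsch–Buttenberg–Wiechell-type rearrangement, deprotonation) should give the lithium acetylide, which is C-acylated by the chloroformate while the benzyl ethers stay unmetalated at −78 °C.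

Step 6
Reactants: 10 methyl 3-[2,4-bis(benzyloxy)-6-heptylphenyl]prop-2-ynoate
Product: 12 (2E)-3-[2,4-bis(benzyloxy)-6-heptylphenyl]-3-methoxyprop-2-enoic acid, via methyl enol ether ester 11 (not isolated)
Conditions: NaOMe (0.3 equiv), MeOH/THF, 60 °C; then NaOH, H2O, 60 °C; then dilute aq. HCl to pH 3, 0 °C
Reagents that add atoms: methanol, CO; sodium hydroxide, [Na+].[OH-]
Why: Oxa-Michael addition of methoxide to the ynoate should give the β-methoxyacrylate, the reversible addition settling on the (E) isomer, and saponification then frees the acid, the enol ether being stable to base and to brief cold acidification.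

Step 7
Reactants: 12 (2E)-3-[2,4-bis(benzyloxy)-6-heptylphenyl]-3-methoxyprop-2-enoic acid
Product: 14 (3E)-4-[2,4-bis(benzyloxy)-6-heptylphenyl]-1-[dimethyl(oxo)-λ6-sulfanylidene]-4-methoxybut-3-en-2-one, via acid chloride 13 (not isolated)
Conditions: (COCl)2, DMF (cat.), CH2Cl2, 0 °C, evaporated; then Me3S(O)I (3 equiv), KOtBu (3 equiv), THF, 65 °C, cooled to 0 °C, 13 added, 0 °C → rt
Reagents that add atoms: trimethylsulfoxonium iodide, C[S+](C)(C)=O.[I-]
Why: Acylation of dimethylsulfoxonium methylide (the Corey–Chaykovsky reagent) by an acid chloride is the standard entry to keto sulfoxonium ylides, a second equivalent of methylide taking up the proton, and the acyl chloride should react at carbonyl far faster than the hindered, donor-substituted β-carbon can accept the ylide.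

Step 8
Reactants: 3 2,4-bis(benzyloxy)benzoic acid (1.3 equiv); 14 (3E)-4-[2,4-bis(benzyloxy)-6-heptylphenyl]-1-[dimethyl(oxo)-λ6-sulfanylidene]-4-methoxybut-3-en-2-one
Product: 16 6,8-bis(benzyloxy)-3-[(E)-2-[2,4-bis(benzyloxy)-6-heptylphenyl]-2-methoxyethenyl]-1H-isochromen-1-one, via keto acid 15 (not isolated)
Conditions: [Cp*RhCl2]2 (4 mol %), AgSbF6 (16 mol %), NaOAc (30 mol %), 4 Å molecular sieves, ClCH2CH2Cl/CF3CH2OH, 80 °C
Reagents that add atoms: none
Why: Acetate-assisted, carboxylate-directed C–H metalation of 3 by the cationic Cp*Rh species of trivalent rhodium should give a five-membered rhodacycle at C1'', after which ylide 14 binds through carbon, loses dimethyl sulfoxide to form a rhodium carbene, and migratory insertion makes the C1''–C1' bond. Protodemetalation releases keto acid 15 and returns the catalyst, so no external oxidant is needed. The carboxyl oxygen of 15 then adds to the C2 ketone in a 6-exo-trig closure and loss of water gives the enol lactone, which is the pyranone ring of isocoumarin 16. The closest known reaction type is the rhodium-catalysed annulation of benzoic acids with α-keto sulfoxonium ylides to 3-substituted isocoumarins. No stereocentre is formed and the enol ether geometry is carried through unchanged. The step needs site selectivity on ring B, secured because the other ortho position of 3 bears a benzyloxy group, and chemoselectivity at the ylide, secured by the C4 enol ether, which removes the 1,3-dicarbonyl chelate and blocks C4 against conjugate arylation.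

Step 9
Reactants: 16 6,8-bis(benzyloxy)-3-[(E)-2-[2,4-bis(benzyloxy)-6-heptylphenyl]-2-methoxyethenyl]-1H-isochromen-1-one
Product: 18 2,4-bis(benzyloxy)-6-{4-[2,4-bis(benzyloxy)-6-heptylphenyl]-2,4-dioxobutyl}benzoic acid, via isocoumarin ketone 17 (not isolated)
Conditions: dilute aq. HCl, THF, 40 °C; then LiOH (aq., excess), THF/H2O, rt; then dilute aq. HCl to pH 4, 0 °C
Reagents that add atoms: water, O; lithium hydroxide, [Li+].[OH-]
Why: Acid hydrolysis of the dienyl methyl ether should release the C4 ketone, and saponification of the enol lactone then opens the isocoumarin to the carboxylate and the C2 ketone, the 1,3-diketone resting as its enolate in base (which guards against retro-Claisen cleavage) and the mild cold acidification avoiding relactonisation.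

Step 10
Reactants: 18 2,4-bis(benzyloxy)-6-{4-[2,4-bis(benzyloxy)-6-heptylphenyl]-2,4-dioxobutyl}benzoic acid
Product: 20 rac-2-[(5-heptyl-2,7-dihydroxy-4-oxo-3,4-dihydro-2H-chromen-2-yl)methyl]-4,6-dihydroxybenzoic acid, via open-chain diketo acid 19 (not isolated)
Conditions: H2 (1 atm), Pd/C (10 wt %), EtOAc, rt; filtered, evaporated below 30 °C
Reagents that add atoms: none
Why: Hydrogenolysis of the four aryl benzyl ethers frees the ring A phenol ortho to the C4 ketone, which should add to the C2 ketone in a 6-exo-trig hemiketalisation; nothing biases the two faces of C2, so the new stereocentre forms as the racemate, and the neutral non-alcoholic solvent prevents mixed-ketal formation and dehydration to the chromone.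

Step 11
Reactants: 20 rac-2-[(5-heptyl-2,7-dihydroxy-4-oxo-3,4-dihydro-2H-chromen-2-yl)methyl]-4,6-dihydroxybenzoic acid
Product: 21 2-{[(2R)-5-heptyl-2,7-dihydroxy-4-oxo-3,4-dihydro-2H-chromen-2-yl]methyl}-4,6-dihydroxybenzoic acid
Conditions: preparative HPLC, immobilised amylose tris(3,5-dimethylphenylcarbamate) phase, hexane/i-PrOH/AcOH (0.1 %), 5 °C; fractions evaporated below 20 °C
Reagents that add atoms: none
Why: Resolution by chromatography on a chiral stationary phase, in which the (2R) enantiomer is obtained by separation rather than by induction, its configuration to be assigned by electronic circular dichroism against calculation, while the (2S) fraction can be re-equilibrated through the open diketone and recycled.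

**Compound list**

1 | 2,4-dihydroxybenzoic acid | O=C(O)c1ccc(O)cc1O | starting material
2 | benzyl 2,4-bis(benzyloxy)benzoate | O=C(OCc1ccccc1)c1ccc(OCc2ccccc2)cc1OCc1ccccc1 | intermediate
3 | 2,4-bis(benzyloxy)benzoic acid | OC(=O)c1ccc(OCc2ccccc2)cc1OCc1ccccc1 | intermediate
4 | 3,5-bis(benzyloxy)benzyl bromide | BrCc1cc(OCc2ccccc2)cc(OCc2ccccc2)c1 | starting material
5 | hexylmagnesium bromide | CCCCCC[Mg]Br | starting material
6 | 1,3-bis(benzyloxy)-5-heptylbenzene | CCCCCCCc1cc(OCc2ccccc2)cc(OCc2ccccc2)c1 | intermediate
7 | 2,4-bis(benzyloxy)-6-heptylbenzaldehyde | CCCCCCCc1cc(OCc2ccccc2)cc(OCc2ccccc2)c1C=O | intermediate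
8 | 1,5-bis(benzyloxy)-2-(2,2-dibromoethenyl)-3-heptylbenzene | CCCCCCCc1cc(OCc2ccccc2)cc(OCc2ccccc2)c1C=C(Br)Br | intermediate
9 | lithium [2,4-bis(benzyloxy)-6-heptylphenyl]ethynide | CCCCCCCc1cc(OCc2ccccc2)cc(OCc2ccccc2)c1C#C[Li] | intermediate
10 | methyl 3-[2,4-bis(benzyloxy)-6-heptylphenyl]prop-2-ynoate | CCCCCCCc1cc(OCc2ccccc2)cc(OCc2ccccc2)c1C#CC(=O)OC | intermediate
11 | methyl (2E)-3-[2,4-bis(benzyloxy)-6-heptylphenyl]-3-methoxyprop-2-enoate | CO/C(=C/C(=O)OC)c1c(CCCCCCC)cc(OCc2ccccc2)cc1OCc1ccccc1 | intermediate
12 | (2E)-3-[2,4-bis(benzyloxy)-6-heptylphenyl]-3-methoxyprop-2-enoic acid | CO/C(=C/C(=O)O)c1c(CCCCCCC)cc(OCc2ccccc2)cc1OCc1ccccc1 | intermediate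
13 | (2E)-3-[2,4-bis(benzyloxy)-6-heptylphenyl]-3-methoxyprop-2-enoyl chloride | CO/C(=C/C(=O)Cl)c1c(CCCCCCC)cc(OCc2ccccc2)cc1OCc1ccccc1 | intermediate
14 | (3E)-4-[2,4-bis(benzyloxy)-6-heptylphenyl]-1-[dimethyl(oxo)-λ6-sulfanylidene]-4-methoxybut-3-en-2-one | CO/C(=C/C(=O)C=S(C)(C)=O)c1c(CCCCCCC)cc(OCc2ccccc2)cc1OCc1ccccc1 | intermediate
15 | 2,4-bis(benzyloxy)-6-[(3E)-4-[2,4-bis(benzyloxy)-6-heptylphenyl]-4-methoxy-2-oxobut-3-en-1-yl]benzoic acid | CO/C(=C/C(=O)Cc1cc(OCc2ccccc2)cc(OCc2ccccc2)c1C(=O)O)c1c(CCCCCCC)cc(OCc2ccccc2)cc1OCc1ccccc1 | intermediate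
16 | 6,8-bis(benzyloxy)-3-[(E)-2-[2,4-bis(benzyloxy)-6-heptylphenyl]-2-methoxyethenyl]-1H-isochromen-1-one | CO/C(=C/c1cc2cc(OCc3ccccc3)cc(OCc3ccccc3)c2c(=O)o1)c1c(CCCCCCC)cc(OCc2ccccc2)cc1OCc1ccccc1 | intermediate
17 | 6,8-bis(benzyloxy)-3-{2-[2,4-bis(benzyloxy)-6-heptylphenyl]-2-oxoethyl}-1H-isochromen-1-one | CCCCCCCc1cc(OCc2ccccc2)cc(OCc2ccccc2)c1C(=O)Cc1cc2cc(OCc3ccccc3)cc(OCc3ccccc3)c2c(=O)o1 | intermediate
18 | 2,4-bis(benzyloxy)-6-{4-[2,4-bis(benzyloxy)-6-heptylphenyl]-2,4-dioxobutyl}benzoic acid | CCCCCCCc1cc(OCc2ccccc2)cc(OCc2ccccc2)c1C(=O)CC(=O)Cc1cc(OCc2ccccc2)cc(OCc2ccccc2)c1C(=O)O | intermediate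
19 | 2-[4-(2-heptyl-4,6-dihydroxyphenyl)-2,4-dioxobutyl]-4,6-dihydroxybenzoic acid | CCCCCCCc1cc(O)cc(O)c1C(=O)CC(=O)Cc1cc(O)cc(O)c1C(=O)O | intermediate
20 | rac-2-[(5-heptyl-2,7-dihydroxy-4-oxo-3,4-dihydro-2H-chromen-2-yl)methyl]-4,6-dihydroxybenzoic acid | CCCCCCCc1cc(O)cc2c1C(=O)CC(O)(Cc1cc(O)cc(O)c1C(=O)O)O2 | intermediate
21 | 2-{[(2R)-5-heptyl-2,7-dihydroxy-4-oxo-3,4-dihydro-2H-chromen-2-yl]methyl}-4,6-dihydroxybenzoic acid | CCCCCCCc1cc(O)cc2c1C(=O)C[C@@](O)(Cc1cc(O)cc(O)c1C(=O)O)O2 | target

**Count**

Total steps: 11. Longest linear sequence: 10 steps (steps 2 to 11, from 4 to 21); step 1 supplies the second partner of step 8.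

**Steps most likely to fail**

Step 8. The cationic rhodium catalyst may be tied up by the electron-rich alkenyl ketone, or traces of acid and water may strip the enol ether before annulation, so that a chelating 1,3-diketone ylide forms and carbene transfer stalls. Incomplete lactonisation alone would not matter, because 15 is converted into 18 under the acid stage of step 9. The fallback buys the C1''–C1' bond with the starting material and makes C1'–C2 by acylation of a benzylic anion. It sets out from 12, which is converted with carbonyldiimidazole and N,O-dimethylhydroxylamine hydrochloride into (2E)-3-[2,4-bis(benzyloxy)-6-heptylphenyl]-N,3-dimethoxy-N-methylprop-2-enamide F1. Methyl 2,4-bis(benzyloxy)-6-methylbenzoate F2, made from commercial methyl 2,4-dihydroxy-6-methylbenzoate with BnBr and K2CO3, is deprotonated at its benzylic methyl group with LDA in THF at −78 °C (lateral lithiation) and acylated by F1. This should give methyl 2,4-bis(benzyloxy)-6-[(3E)-4-[2,4-bis(benzyloxy)-6-heptylphenyl]-4-methoxy-2-oxobut-3-en-1-yl]benzoate F3. Enol lactonisation of F3 with NaH in THF, with loss of methanol, returns to the route at 16.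

Step 11. The enantiomers may interconvert on the column or during evaporation through ring–chain tautomerism, so that the peaks merge and the collected material loses optical purity. The fallback turns this lability to advantage in a crystallisation-induced diastereomer transformation. It sets out from 20, which is stirred with 1-phenylethylamine (one enantiomer) in ethyl acetate/heptane, so that the less soluble salt deposits while the solution re-equilibrates through the open diketone. That enantiomer, or another chiral base, would be chosen in a small screen so that the salt of the (2R) acid is the one that crystallises, shown here as 1-phenylethylammonium 2-{[(2R)-5-heptyl-2,7-dihydroxy-4-oxo-3,4-dihydro-2H-chromen-2-yl]methyl}-4,6-dihydroxybenzoate F4. Cold partition of F4 between ethyl acetate and dilute aqueous citric acid returns to the route at 21.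

Step 7. At the acid chloride stage, HCl may cleave the enol ether, or the ortho benzyloxy oxygen of ring A, held next to the acyl carbon in the (E) isomer, may attack it with loss of benzyl chloride and lactonisation. The fallback replaces the acid chloride by an isolable active ester made under neutral carbodiimide conditions. It sets out from 12, which is coupled with 4-nitrophenol (EDC hydrochloride, DMAP cat., CH2Cl2) to give 4-nitrophenyl (2E)-3-[2,4-bis(benzyloxy)-6-heptylphenyl]-3-methoxyprop-2-enoate F5. Treatment of F5 with dimethylsulfoxonium methylide in THF at 0 °C → rt, a known acylation of this ylide by aryl esters, returns to the route at 14.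

**Further compounds**

F1 | step 8 | (2E)-3-[2,4-bis(benzyloxy)-6-heptylphenyl]-N,3-dimethoxy-N-methylprop-2-enamide | CO/C(=C/C(=O)N(C)OC)c1c(CCCCCCC)cc(OCc2ccccc2)cc1OCc1ccccc1
F2 | step 8 | methyl 2,4-bis(benzyloxy)-6-methylbenzoate | COC(=O)c1c(C)cc(OCc2ccccc2)cc1OCc1ccccc1
F3 | step 8 | methyl 2,4-bis(benzyloxy)-6-[(3E)-4-[2,4-bis(benzyloxy)-6-heptylphenyl]-4-methoxy-2-oxobut-3-en-1-yl]benzoate | CO/C(=C/C(=O)Cc1cc(OCc2ccccc2)cc(OCc2ccccc2)c1C(=O)OC)c1c(CCCCCCC)cc(OCc2ccccc2)cc1OCc1ccccc1
F4 | step 11 | 1-phenylethylammonium 2-{[(2R)-5-heptyl-2,7-dihydroxy-4-oxo-3,4-dihydro-2H-chromen-2-yl]methyl}-4,6-dihydroxybenzoate (hand of the amine not drawn) | CCCCCCCc1cc(O)cc2c1C(=O)C[C@@](O)(Cc1cc(O)cc(O)c1C(=O)[O-])O2.CC([NH3+])c1ccccc1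
F5 | step 7 | 4-nitrophenyl (2E)-3-[2,4-bis(benzyloxy)-6-heptylphenyl]-3-methoxyprop-2-enoate | CO/C(=C/C(=O)Oc1ccc(cc1)[N+](=O)[O-])c1c(CCCCCCC)cc(OCc2ccccc2)cc1OCc1ccccc1
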